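At 10.0 h, Monday's run, with its larger impurity charge, holds 18.2% target against Sunday's 16.4%, yet the target is falling in both runs. You want a quantity that stays put while the target falls.

| setting | Sunday's | Monday's | flask |
|---|---|---|---|
| substrate | 46 mM | 46 mM | 46 mM |
| coupling partner | 82.8 mM | 82.8 mM | 82.8 mM |
| free catalyst | 2.3 mM | 2.3 mM | 2.3 mM |
| impurity | 0.21 mM | 0.84 mM | 0.42 mM |
| remark | run made earlier | run made earlier |  |
| time |  |  | 15 h |

| run | time / h | target / % | isomer of the product / % | substrate / % |
|---|---|---|---|---|
| Sunday's | 0.833 | 14.7 | 6.9 | 78.2 |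
| Sunday's | 2.50 | 24.8 | 18.0 | 57.6 |
| Sunday's | 4.00 | 24.3 | 26.1 | 49.3 |
| Sunday's | 6.00 | 22.1 | 35.5 | 42.2 |
| Sunday's | 10.0 | 16.4 | 50.2 | 32.8 |
| Monday's | 0.833 | 14.7 | 6.9 | 78.5 |
| Monday's | 2.50 | 24.7 | 16.5 | 57.9 |
| Monday's | 4.00 | 25.4 | 24.9 | 49.5 |
| Monday's | 6.00 | 23.9 | 33.2 | 43.0 |
| Monday's | 10.0 | 18.2 | 46.5 | 33.5 |

(each reading ± 0.3 percentage points)

* ratio of target to isomer of the product at 6.0 min
* ratio of target to isomer of the product at 15 h
* which of target and isomer of the product there is more of at 15 h

- what was read earlier has a scatter of 0.3 percentage points, one standard deviation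

Write the balance of the substrate, the limiting reagent, since it is charged in less than the coupling partner. Substrate, target and isomer sum to 99.4% of the charge in Sunday's run and 98.2% in Monday's at 10.0 h, so the three come close to the charge without closing it exactly, and I take each substrate lost to take one coupling partner with it. So you know c(coupling partner) at every reading.

9.64 M⁻¹10.4 M⁻¹10.0 M⁻¹Now form c(target)/(c(substrate)·c(coupling partner)), the reaction quotient of the step to target. In Sunday's run it reads 9.32 M⁻¹ at 6.00 h and 9.64 M⁻¹ at 10.0 h, and Monday's gives 10.4 M⁻¹ at 10.0 h. The late plateau of this quotient, 10.0 M⁻¹ as the mean of the two last readings, is what you carry.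

0.0627 h⁻¹24.2%11.6%64.1%0.182The flask's impurity lies between the two runs, so take their mean substrate, which falls at 0.0627 h⁻¹ late on. Carried to 15 h, that leaves 24.2% substrate. The quotient then gives 11.6% target, the balance, with the three counted as the whole charge, gives 64.1% isomer, and the ratio is 0.182.

The forecast, reasoning from “direct formation from substrate, plus slow first-order conversion of target”, gave 2.6 and 0.19, a little above my ratio, with isomer of the product ahead.

The flask gives 2.74 and 0.195, with 12.0% target and 61.8% isomer, so isomer of the product leads.

    substrate + coupling partner ⇌ target (K = 10.0 M⁻¹, k = 0.0510 M⁻¹ min⁻¹)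
    substrate + coupling partner ⇌ isomer of the product (K = 680 M⁻¹, k = 0.0180 M⁻¹ min⁻¹)
    target + free catalyst ⇌ isomer of the product + free catalyst, rate k3*[free catalyst]*[target] forward; the back reaction follows from the equilibrium constant (k = 0.690 M⁻¹ min⁻¹)
    substrate + coupling partner → uncatalysed product (k = 3.80 × 10⁻⁴ M⁻¹ min⁻¹)
    free catalyst + impurity → spent catalyst (k = 47.0 M⁻¹ min⁻¹)

At 15.0 h this flask makes target at 0.0702 of the rate at which it uses it up, each step taken net, while its quotient stands at 9.84 M⁻¹. The neighbour charged with 180 mM substrate has its coupling partner down to 10.3% of its charge at 15.0 h, with 5.39% target, and its quotient reads 10.7 M⁻¹.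

Readings and results were generated by integration with constants of no real substance; the scatter is artificial.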